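**Retrosynthetic overview**
1. Target 15 ⇒ 11: the 2-pyrone is built last, by γ-oxalylation (vinylogous Claisen) of a 3-methylbut-2-enoate side chain, then acid enol-lactonisation and ester hydrolysis.
2. 11 ⇒ 8 + 9: trans-selective C3 alkylation of the (R)-lactone enolate with a bromo-enoate.
3. 8 ⇒ 7 ⇒ 4: dealkoxycarbonylation; aryl-cuprate homoconjugate opening of a cyclopropane-fused lactone installs the 3,4-dimethoxybenzyl group.
4. 4 ⇒ 1 + 2: a malonate/(R)-epichlorohydrin cascade closes the cyclopropane and the γ-lactone in one flask and fixes the future lactone C4 centre.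
5. Ring order: cyclopropane + γ-butyrolactone together (step 1), cyclopropane opened (step 2), 2-pyrone (step 5).

Assumption: commercial ethyl 4-bromo-3-methylbut-2-enoate is taken as its (E)-isomer; the alkene geometry is erased in step 5, so E/Z purity is not critical.

**Step 1**
Reactants: 1 dimethyl malonate; 2 (R)-epichlorohydrin
Product: 4 methyl (1S,5R)-2-oxo-3-oxabicyclo[3.1.0]hexane-1-carboxylate, via epoxy malonate 3 (not isolated)
Conditions: NaOMe (1.1 equiv), MeOH, 0 °C → reflux, 16 h
Reagents that add atoms: none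
Why: Double alkylation of malonate by the bis-electrophile runs as a cascade (SN2 epoxide opening, chloride displacement to a new epoxide, 3-exo-tet cyclopropanation with inversion at the stereogenic carbon, lactonisation) that forms both rings at once; the single inversion turns the (R)-epoxide centre into C5 (R), and C1 (S) follows because only the cis-fused bicycle can lactonise.

**Step 2**
Reactants: 4 methyl (1S,5R)-2-oxo-3-oxabicyclo[3.1.0]hexane-1-carboxylate; 5 4-bromo-1,2-dimethoxybenzene
Product: 7 methyl (3S,4R)-4-(3,4-dimethoxybenzyl)-2-oxotetrahydrofuran-3-carboxylate, via aryl Grignard reagent 6 (not isolated)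
Conditions: 5, Mg, THF, 40 °C; then 4, CuI (10 mol%), THF, −30 → −10 °C; 1 M HCl work-up
Reagents that add atoms: none
Why: Copper-catalysed homoconjugate addition (SN2-type opening of a doubly activated cyclopropane) by the aryl Grignard reagent at the unsubstituted CH2 gives the malonate-type enolate; C4 is not touched and stays (R), while the enolisable C3 settles trans (3S) and is removed as a stereocentre in step 3.

**Step 3**
Reactants: 7 methyl (3S,4R)-4-(3,4-dimethoxybenzyl)-2-oxotetrahydrofuran-3-carboxylate
Product: 8 (R)-4-(3,4-dimethoxybenzyl)dihydrofuran-2(3H)-one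
Conditions: LiCl (2 equiv), DMSO–H2O (10:1), 140 °C
Reagents that add atoms: none
Why: Krapcho dealkoxycarbonylation (chloride SN2 at the methyl ester, loss of CO2, protonation) removes the activating ester; C4 (R) is not involved.

**Step 4**
Reactants: 8 (R)-4-(3,4-dimethoxybenzyl)dihydrofuran-2(3H)-one; 9 ethyl (E)-4-bromo-3-methylbut-2-enoate
Product: 11 ethyl (E)-4-[(3R,4R)-4-(3,4-dimethoxybenzyl)-2-oxotetrahydrofuran-3-yl]-3-methylbut-2-enoate, via lithium enolate 10 (not isolated)
Conditions: LiHMDS (1.05 equiv), THF, −78 °C; then 9 (1.2 equiv), DMPU, −78 → −40 °C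
Reagents that add atoms: none
Why: SN2 alkylation of the lactone lithium enolate with the allylic bromide takes place on the face opposite the C4 benzyl group, which sets C3 (R) trans to C4, the usual outcome for β-substituted γ-butyrolactone enolates.

**Step 5**
Reactants: 11 ethyl (E)-4-[(3R,4R)-4-(3,4-dimethoxybenzyl)-2-oxotetrahydrofuran-3-yl]-3-methylbut-2-enoate; 12 diethyl oxalate
Product: 15 target acid 4-{[(3R,4R)-4-(3,4-dimethoxybenzyl)-2-oxotetrahydrofuran-3-yl]methyl}-2-oxo-2H-pyran-6-carboxylic acid, via potassium dienolate 13 (not isolated), via pyrone ethyl ester 14 (not isolated)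
Conditions: KOt-Bu (2 equiv), 12 (3 equiv), THF, 0 °C → rt, slow addition of 11; then conc. HCl–AcOH (1:1), 90 °C
Reagents that add atoms: water, O
Why: Vinylogous Claisen condensation of the dienolate with diethyl oxalate at the γ-methyl group gives the stabilised 2-hydroxymuconate enolate, and hot HCl then closes the 2-pyrone by enol lactonisation and hydrolyses the 6-ester (the classical oxalate route to 2-pyrone-6-carboxylic acids); the trans lactone is also the thermodynamic isomer, so reversible deprotonation at C3 by the alkoxide does not erode it.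

**Compound list**
1 | dimethyl malonate | COC(=O)CC(=O)OC | starting material
2 | (R)-epichlorohydrin | ClC[C@H]1CO1 | starting material
3 | dimethyl 2-{[(2R)-oxiran-2-yl]methyl}malonate | COC(=O)C(C(=O)OC)C[C@@H]1CO1 | intermediate
4 | methyl (1S,5R)-2-oxo-3-oxabicyclo[3.1.0]hexane-1-carboxylate | COC(=O)[C@]12C[C@H]1COC2=O | intermediate
5 | 4-bromo-1,2-dimethoxybenzene | COc1ccc(Br)cc1OC | starting material
6 | (3,4-dimethoxyphenyl)magnesium bromide | COc1ccc([Mg]Br)cc1OC | intermediate
7 | methyl (3S,4R)-4-(3,4-dimethoxybenzyl)-2-oxotetrahydrofuran-3-carboxylate | COC(=O)[C@@H]1[C@@H](Cc2ccc(OC)c(OC)c2)COC1=O | intermediate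
8 | (R)-4-(3,4-dimethoxybenzyl)dihydrofuran-2(3H)-one | COc1ccc(C[C@H]2COC(=O)C2)cc1OC | intermediate
9 | ethyl (E)-4-bromo-3-methylbut-2-enoate | CCOC(=O)/C=C(\C)CBr | starting material
10 | lithium enolate of 8, lithium (R)-3-(3,4-dimethoxybenzyl)-2,3-dihydrofuran-5-olate | COc1ccc(C[C@H]2COC([O-])=C2)cc1OC.[Li+] | intermediate
11 | ethyl (E)-4-[(3R,4R)-4-(3,4-dimethoxybenzyl)-2-oxotetrahydrofuran-3-yl]-3-methylbut-2-enoate | COc1ccc(C[C@H]2COC(=O)[C@@H]2C/C(C)=C/C(=O)OCC)cc1OC | intermediate
12 | diethyl oxalate | CCOC(=O)C(=O)OCC | starting material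
13 | potassium 1,6-diethoxy-4-{[(3R,4R)-4-(3,4-dimethoxybenzyl)-2-oxotetrahydrofuran-3-yl]methyl}-1,6-dioxohexa-2,4-dien-2-olate (mixture of double-bond isomers) | COc1ccc(C[C@H]2COC(=O)[C@@H]2CC(=CC(=O)OCC)C=C([O-])C(=O)OCC)cc1OC.[K+] | intermediate
14 | ethyl 4-{[(3R,4R)-4-(3,4-dimethoxybenzyl)-2-oxotetrahydrofuran-3-yl]methyl}-2-oxo-2H-pyran-6-carboxylate | COc1ccc(C[C@H]2COC(=O)[C@@H]2Cc2cc(C(=O)OCC)oc(=O)c2)cc1OC | intermediate
15 | 4-{[(3R,4R)-4-(3,4-dimethoxybenzyl)-2-oxotetrahydrofuran-3-yl]methyl}-2-oxo-2H-pyran-6-carboxylic acid | COc1ccc(C[C@H]2COC(=O)[C@@H]2Cc2cc(C(=O)O)oc(=O)c2)cc1OC | target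

**Total step count:** 5
**Longest linear sequence:** 5 steps (1 + 2 → 4 → 7 → 8 → 11 → 15)

**Steps most likely to fail**

Step 5 is the riskiest. The γ-methyl group must be oxalylated in preference to the allylic CH2, and the dienolate can instead attack the lactone carbonyl intramolecularly (a five-membered Claisen closure); excess oxalate and slow addition of 11 are meant to suppress this. The fallback sets out from 8 and 12 and brings the pyrone in ready-made. Commercial ethyl 3-methylbut-2-enoate and 12 are condensed (KOEt, Et2O; then HCl, EtOH) to ethyl 4-methyl-2-oxo-2H-pyran-6-carboxylate F1. Radical bromination (NBS, AIBN, PhCF3, 80 °C) gives ethyl 4-(bromomethyl)-2-oxo-2H-pyran-6-carboxylate F2. The lithium enolate 10 of lactone 8 is alkylated with F2 at −78 °C, trans to the benzyl group, and the route is rejoined at pyrone ester 14, which is hydrolysed (HCl, AcOH, 90 °C) to 15.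

Step 4 is next. The basic lactone enolate may deprotonate 9, or add to it in Michael fashion and close a cyclopropane, instead of direct SN2 displacement. The fallback sets out from 7, whose malonate-type C3–H allows alkylation with 9 under mild conditions (K2CO3, acetone, rt). This gives methyl (3R,4R)-4-(3,4-dimethoxybenzyl)-3-[(E)-4-ethoxy-2-methyl-4-oxobut-2-en-1-yl]-2-oxotetrahydrofuran-3-carboxylate F3. Krapcho dealkoxycarbonylation (LiCl, wet DMSO, 140 °C) then gives 11 together with its C3 epimer. Equilibration with DBU (toluene, 80 °C), or simply the alkoxide of step 5, converges on the trans isomer, and the route is rejoined at 11.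

Step 2 is third. The aryl Grignard reagent may attack the lactone or ester carbonyl of 4 in competition with cyclopropane opening. The fallback sets out from 4 and opens the cyclopropane with iodide (MgI2, THF, rt; dilute HCl) to methyl (3S,4R)-4-(iodomethyl)-2-oxotetrahydrofuran-3-carboxylate F4. Nickel-catalysed reductive cross-electrophile coupling of F4 with 5 (NiI2, 4,4'-di-tert-butyl-2,2'-bipyridine, Zn, DMA, 60 °C) then rejoins the route at 7.

**Further compounds**
F1 | step 5 | ethyl 4-methyl-2-oxo-2H-pyran-6-carboxylate | CCOC(=O)c1cc(C)cc(=O)o1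
F2 | step 5 | ethyl 4-(bromomethyl)-2-oxo-2H-pyran-6-carboxylate | CCOC(=O)c1cc(CBr)cc(=O)o1
F3 | step 4 | methyl (3R,4R)-4-(3,4-dimethoxybenzyl)-3-[(E)-4-ethoxy-2-methyl-4-oxobut-2-en-1-yl]-2-oxotetrahydrofuran-3-carboxylate | COC(=O)[C@@]1(C/C(C)=C/C(=O)OCC)[C@@H](Cc2ccc(OC)c(OC)c2)COC1=O
F4 | step 2 | methyl (3S,4R)-4-(iodomethyl)-2-oxotetrahydrofuran-3-carboxylate | COC(=O)[C@@H]1[C@@H](CI)COC1=O
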